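The target's benzene ring (C3a, C4–C7, C7a) carries a one-carbon arm on C4, a two-carbon arm on C5 and an oxymethyl on C6, beside the fused gem-dimethylcyclopentane (C1–C3). This pattern is read as an indane-4,5-aryne that has inserted into a malonate tethered through the C6 oxymethyl. In one operation the linear triyne malonate 9 should cycloisomerise (C3a–C7a and C6–C7), its enolate carbon should bond to C5 as a six-membered lactone, and its CO2Me should shift to C4, giving tricycle 13. The precursor is the methyl malonate ester of 7,7-dimethyldeca-2,4,9-triyn-1-ol. A lactone transposition then tells the three arms apart.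

Key step: step 7

Remark on the chemistry: the target has no stereocentre. Indane locants are used throughout (C2 gem-dimethyl, C4 acetoxymethyl, C5 2-chloroethyl, C6 butanoyloxymethyl, C7 H).

Step 1
Reactants: 1 3,3-dimethylglutaric anhydride
Product: 2 3,3-dimethylpentane-1,5-diol
Conditions: LiAlH4, THF, 0 °C to reflux; aqueous NaOH work-up
Reagents that add atoms: none
Why: Hydride reduction of a cyclic anhydride takes both acyl carbons to primary alcohols, and the substrate has no other functional group.

Step 2
Reactants: 2 3,3-dimethylpentane-1,5-diol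
Product: 3 3,3-dimethylpentanedial
Conditions: (COCl)2, DMSO, CH2Cl2, −78 °C; then Et3N, to 0 °C; used crude
Reagents that add atoms: none
Why: In a Swern oxidation both hydroxyls are activated before base is added, so the dialdehyde should form without lactol-derived lactone, and it is used at once because 1,5-dialdehydes hydrate and oligomerise on standing.

Step 3
Reactants: 3 3,3-dimethylpentanedial
Product: 4 4,4-dimethylhepta-1,6-diyne
Conditions: dimethyl (1-diazo-2-oxopropyl)phosphonate (2.5 equiv), K2CO3, MeOH, 0 °C to rt; pentane extraction, careful distillation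
Reagents that add atoms: dimethyl (1-diazo-2-oxopropyl)phosphonate, CC(=O)C(=[N+]=[N-])P(=O)(OC)OC
Why: Twofold Seyferth–Gilbert homologation with the Ohira–Bestmann reagent turns each aldehyde into a terminal alkyne under carbonate conditions too mild to isomerise the product.

Step 4
Reactants: 5 prop-2-yn-1-ol (propargyl alcohol)
Product: 6 3-bromoprop-2-yn-1-ol
Conditions: NBS, AgNO3 (10 mol%), acetone, rt; used freshly prepared
Reagents that add atoms: N-bromosuccinimide, O=C1CCC(=O)N1Br
Why: Silver-catalysed electrophilic bromination of a terminal alkyne with NBS gives the 1-bromoalkyne and leaves the hydroxyl untouched.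

Step 5
Reactants: 4 4,4-dimethylhepta-1,6-diyne (4 equiv), 6 3-bromoprop-2-yn-1-ol
Product: 7 7,7-dimethyldeca-2,4,9-triyn-1-ol
Conditions: CuCl (5 mol%), NH2OH·HCl, 30% aq. n-BuNH2, CH2Cl2, 0 °C, slow addition of 6
Reagents that add atoms: none
Why: Cadiot–Chodkiewicz cross-coupling joins a terminal alkyne to a 1-bromoalkyne through a copper acetylide while hydroxylamine keeps the copper monovalent, and the excess of symmetric diyne (recovered by distillation) should hold coupling to one terminus.

Step 6
Reactants: 7 7,7-dimethyldeca-2,4,9-triyn-1-ol, 8 methyl 3-chloro-3-oxopropanoate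
Product: 9 methyl 7,7-dimethyldeca-2,4,9-triyn-1-yl malonate
Conditions: pyridine, CH2Cl2, 0 °C
Reagents that add atoms: none
Why: Acylation of a primary propargylic alcohol by an acid chloride with pyridine at 0 °C is routine ester formation and does not disturb the triyne.

Step 7
Reactants: 9 methyl 7,7-dimethyldeca-2,4,9-triyn-1-yl malonate
Product: 13 tricyclic lactone ester (methyl 7,7-dimethyl-3-oxo-1,3,4,6,7,8-hexahydrocyclopenta[g]isochromene-5-carboxylate), via sodium malonate enolate 10 (not isolated), via indanyne enolate 11 (not isolated), via sodium lactone enolate 12 (not isolated)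
Conditions: NaH (1.0 equiv), 15-crown-5 (1.0 equiv), THF, 0 °C; solvent exchange to 1,2-dichlorobenzene (0.005 M), 185 °C, sealed vessel, argon; AcOH quench at rt
Reagents that add atoms: none
Why: Proposed new method: one equivalent of NaH converts the malonate into enolate 10, a base too weak to isomerise the skipped alkynes; on heating, the 1,3-diyne and the terminal alkyne, held by the CH2–CMe2–CH2 tether, should undergo a thermal hexadehydro-Diels–Alder reaction that forms C3a–C7a and C6–C7 and leaves aryne 11 with its strained bond at C4–C5, after which the enolate carbon adds to C5, the C4 aryl anion attacks the adjacent methyl ester carbonyl, and the four-membered alkoxide opens to lactone enolate 12 with CO2Me on C4 (protonated to 13 on quench). The closest known chemistry is the thermal cycloisomerisation of tethered triynes with intramolecular capture of the aryne, and the insertion of fluoride-generated arynes into the C–C bond of malonates and β-keto esters (acyl-alkylation); the two have not been combined. The cyclopentane and the benzene ring close together in the formal intramolecular [4+2] (five-membered ring through the three-atom tether, helped by the gem-dimethyl effect), and the lactone closes by 6-exo-dig attack of the tethered carbon nucleophile on the aryne. No stereocentre is created. Three selectivities are needed: bonding at C5 and not C4 (the tether from the C6 oxymethyl reaches only C5, which is also the wider-angled aryne carbon away from the ring fusion), carbon and not oxygen attack (a soft neutral aryne bonds to the carbon terminus of a stabilised enolate, as it does intermolecularly), and transfer of the methyl ester and not the lactone carbonyl (the latter would require a three-atom bridge across meta positions). The open points are the temperature that the unactivated terminal alkyne demands and a possible [3,3] shift or 5-exo addition of the enolate within the propargylic ester before the aryne forms.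

Step 8
Reactants: 13 tricyclic lactone ester
Product: 15 hydroxymethyl aryl lactone (C4 carboxyl lactonised onto the C5 CH2CH2O arm; C6 CH2OH free), via diol ester 14 (not isolated)
Conditions: LiBH4 (1.1 equiv), THF, 0 °C; aq. NH4Cl; then CSA (10 mol%), CH2Cl2, rt
Reagents that add atoms: none
Why: Chemoselective borohydride reduction should open the aliphatic lactone well before the doubly ortho-substituted aryl methyl ester reacts, and in diol ester 14 only the C5 hydroxyethyl can reach the C4 ester, so acid-catalysed transesterification closes the six-membered aryl lactone and leaves the C6 hydroxymethyl free.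

Step 9
Reactants: 15 hydroxymethyl aryl lactone
Product: 17 [5-(2-chloroethyl)-6-(chloromethyl)-2,2-dimethylindan-4-yl]methanol, via acyl chloride 16 (not isolated)
Conditions: SOCl2 (neat), ZnCl2 (10 mol%), 75 °C; evaporate; then LiBH4, THF, −20 to 0 °C; cold aq. NH4Cl
Reagents that add atoms: thionyl chloride, O=S(Cl)Cl
Why: Thionyl chloride converts the benzylic alcohol into its chloride and, with ZnCl2, opens the aryl lactone by chloride attack at the O–CH2 carbon (the known conversion of lactones into ω-chloroalkyl acyl chlorides), and cold LiBH4 then reduces only the acyl chloride of 16 because benzyl and alkyl chlorides are inert to it.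

Step 10
Reactants: 17 [5-(2-chloroethyl)-6-(chloromethyl)-2,2-dimethylindan-4-yl]methanol
Product: 18 [5-(2-chloroethyl)-4-(hydroxymethyl)-2,2-dimethylindan-6-yl]methyl butanoate
Conditions: sodium butanoate (1.5 equiv), DMF, 45 °C
Reagents that add atoms: sodium butanoate, CCCC(=O)[O-].[Na+]
Why: SN2 displacement by a carboxylate is far faster at the benzylic chloride than at the primary alkyl chloride, and the weakly basic butanoate neither deprotonates the free C4 hydroxyl nor eliminates HCl.

Step 11
Reactants: 18 [5-(2-chloroethyl)-4-(hydroxymethyl)-2,2-dimethylindan-6-yl]methyl butanoate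
Product: 19 [4-(acetoxymethyl)-5-(2-chloroethyl)-2,2-dimethylindan-6-yl]methyl butanoate (target)
Conditions: Ac2O, pyridine, DMAP (5 mol%), CH2Cl2, 0 °C to rt
Reagents that add atoms: acetic anhydride, CC(=O)OC(C)=O
Why: DMAP-catalysed acetylation of the remaining primary benzylic alcohol is routine and affects neither the butanoate nor the alkyl chloride.

Compound list
1 | 3,3-dimethylglutaric anhydride | CC1(C)CC(=O)OC(=O)C1 | starting material
2 | 3,3-dimethylpentane-1,5-diol | OCCC(C)(C)CCO | intermediate
3 | 3,3-dimethylpentanedial | O=CCC(C)(C)CC=O | intermediate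
4 | 4,4-dimethylhepta-1,6-diyne | C#CCC(C)(C)CC#C | intermediate
5 | prop-2-yn-1-ol (propargyl alcohol) | C#CCO | starting material
6 | 3-bromoprop-2-yn-1-ol | BrC#CCO | intermediate
7 | 7,7-dimethyldeca-2,4,9-triyn-1-ol | OCC#CC#CCC(C)(C)CC#C | intermediate
8 | methyl 3-chloro-3-oxopropanoate | COC(=O)CC(Cl)=O | starting material
9 | methyl 7,7-dimethyldeca-2,4,9-triyn-1-yl malonate | COC(=O)CC(=O)OCC#CC#CCC(C)(C)CC#C | intermediate
10 | sodium enolate of 9 (not isolated) | [Na+].COC(=O)C=C([O-])OCC#CC#CCC(C)(C)CC#C | intermediate
11 | 2,2-dimethylindan-4,5-yne carrying the malonate enolate on the C6 oxymethyl, sodium salt (not isolated) | [Na+].COC(=O)C=C([O-])OCC1=CC2=C(CC(C)(C)C2)C#C1 | intermediate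
12 | sodium enolate of 13 (not isolated) | [Na+].COC(=O)c1c2CC(C)(C)Cc2cc3COC([O-])=Cc13 | intermediate
13 | methyl 7,7-dimethyl-3-oxo-1,3,4,6,7,8-hexahydrocyclopenta[g]isochromene-5-carboxylate (indane locants: C4 CO2Me; lactone C5–CH2–C(=O)–O–CH2–C6) | COC(=O)c1c2CC(C)(C)Cc2cc3COC(=O)Cc13 | intermediate
14 | methyl 5-(2-hydroxyethyl)-6-(hydroxymethyl)-2,2-dimethylindane-4-carboxylate (not isolated) | COC(=O)c1c2CC(C)(C)Cc2cc(CO)c1CCO | intermediate
15 | 6-(hydroxymethyl)-2,2-dimethylindane-4-carboxylic acid, lactone with the C5 2-hydroxyethyl arm (C4–C(=O)–O–CH2–CH2–C5) | OCc1cc2CC(C)(C)Cc2c2C(=O)OCCc12 | intermediate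
16 | 5-(2-chloroethyl)-6-(chloromethyl)-2,2-dimethylindane-4-carbonyl chloride (not isolated) | O=C(Cl)c1c2CC(C)(C)Cc2cc(CCl)c1CCCl | intermediate
17 | [5-(2-chloroethyl)-6-(chloromethyl)-2,2-dimethylindan-4-yl]methanol | OCc1c2CC(C)(C)Cc2cc(CCl)c1CCCl | intermediate
18 | [5-(2-chloroethyl)-4-(hydroxymethyl)-2,2-dimethylindan-6-yl]methyl butanoate | CCCC(=O)OCc1cc2CC(C)(C)Cc2c(CO)c1CCCl | intermediate
19 | [4-(acetoxymethyl)-5-(2-chloroethyl)-2,2-dimethylindan-6-yl]methyl butanoate | CCCC(=O)OCc1cc2c(c(COC(C)=O)c1CCCl)CC(C)(C)C2 | target

Total step count: 11. Longest linear sequence: 10 steps (steps 1–3 and 5–11, from 1 to 19); step 4 is a one-step branch from 5.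

Steps most likely to fail

Step 7 (proposed method). The enolate may be consumed by a sigmatropic shift or by addition to the diyne before the triyne cycloisomerises. The aryne may be captured at oxygen, or the aryl anion protonated before the ester transfers. The triyne may also decompose at the temperature needed. The fallback uses known chemistry and builds the benzene ring differently; it sets out from diyne 4 and comes back at 15. Monolithiation of excess 4 (n-BuLi, THF, −78 °C) and quenching with CO2 should give 5,5-dimethylocta-2,7-diynoic acid F1. Commercial tert-butyldimethyl(prop-2-yn-1-yloxy)silane, lithiated and opened onto ethylene oxide (n-BuLi, BF3·OEt2, THF, −78 °C), should give 5-[(tert-butyldimethylsilyl)oxy]pent-3-yn-1-ol F2. Carbodiimide esterification (DCC, catalytic DMAP, CH2Cl2, 0 °C) should join them as the ester-tethered triyne 5-[(tert-butyldimethylsilyl)oxy]pent-3-yn-1-yl 5,5-dimethylocta-2,7-diynoate F3. Intramolecular [2+2+2] alkyne cyclotrimerisation catalysed by RhCl(PPh3)3 (toluene, 80 °C) should then form the benzene ring together with the cyclopentane and the six-membered aryl lactone, giving the silyl ether of 15, F4. The linear order of the three alkynes fixes the substitution pattern. TBAF buffered with AcOH should free the hydroxymethyl and give 15.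

Step 9. In hot SOCl2/ZnCl2 the arene may be alkylated by its own benzylic chloride, or the lactone may open incompletely. During the hydride stage the new C4 alkoxide may close onto the chloroethyl arm as a cyclic ether. The fallback avoids the acid-mediated ring opening; it sets out from 15 and comes back at 19. Silylation (TBDPSCl, imidazole, DMF) should give the tert-butyldiphenylsilyl ether of 15, F5. LiAlH4 (THF, 0 °C) should reduce the lactone to the silyl-protected diol F6 (C4 CH2OH, C5 CH2CH2OH). Mesylation of both hydroxyls and chloride exchange (MsCl, Et3N, CH2Cl2, −20 °C; then LiCl, DMF, 50 °C) should give the silyl-protected dichloride F7. CsOAc in DMF at rt should replace only the benzylic chloride, giving the silyl-protected C4 acetate F8. HF·pyridine should then remove the silyl group to give [5-(2-chloroethyl)-6-(hydroxymethyl)-2,2-dimethylindan-4-yl]methyl acetate F9, and butanoyl chloride with pyridine should give 19.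

Step 3. The 1,5-dialdehyde may self-condense or be trapped as a hemiacetal in basic methanol in competition with the twofold homologation, and the low-boiling diyne may be lost on concentration. The fallback sets out from 3 and comes back at 4 by a two-stage Corey–Fuchs sequence. CBr4/PPh3 (CH2Cl2, 0 °C) should convert both aldehydes into dibromoalkenes, giving 1,1,7,7-tetrabromo-4,4-dimethylhepta-1,6-diene F10, a non-volatile intermediate that can be purified. n-BuLi (THF, −78 °C to rt) followed by aqueous quench should then give 4.

Further compounds
F1 | step 7 | 5,5-dimethylocta-2,7-diynoic acid | OC(=O)C#CCC(C)(C)CC#C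
F2 | step 7 | 5-[(tert-butyldimethylsilyl)oxy]pent-3-yn-1-ol | OCCC#CCO[Si](C)(C)C(C)(C)C
F3 | step 7 | 5-[(tert-butyldimethylsilyl)oxy]pent-3-yn-1-yl 5,5-dimethylocta-2,7-diynoate | C#CCC(C)(C)CC#CC(=O)OCCC#CCO[Si](C)(C)C(C)(C)C
F4 | step 7 | tert-butyldimethylsilyl ether of 15 | CC(C)(C)[Si](C)(C)OCc1cc2CC(C)(C)Cc2c2C(=O)OCCc12
F5 | step 9 | tert-butyldiphenylsilyl ether of 15 | CC(C)(C)[Si](OCc1cc2CC(C)(C)Cc2c2C(=O)OCCc12)(c1ccccc1)c1ccccc1
F6 | step 9 | 2-[6-({[tert-butyl(diphenyl)silyl]oxy}methyl)-4-(hydroxymethyl)-2,2-dimethylindan-5-yl]ethanol | CC(C)(C)[Si](OCc1cc2CC(C)(C)Cc2c(CO)c1CCO)(c1ccccc1)c1ccccc1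
F7 | step 9 | tert-butyl{[5-(2-chloroethyl)-4-(chloromethyl)-2,2-dimethylindan-6-yl]methoxy}diphenylsilane | CC(C)(C)[Si](OCc1cc2CC(C)(C)Cc2c(CCl)c1CCCl)(c1ccccc1)c1ccccc1
F8 | step 9 | [6-({[tert-butyl(diphenyl)silyl]oxy}methyl)-5-(2-chloroethyl)-2,2-dimethylindan-4-yl]methyl acetate | CC(C)(C)[Si](OCc1cc2CC(C)(C)Cc2c(COC(C)=O)c1CCCl)(c1ccccc1)c1ccccc1
F9 | step 9 | [5-(2-chloroethyl)-6-(hydroxymethyl)-2,2-dimethylindan-4-yl]methyl acetate | CC(=O)OCc1c2CC(C)(C)Cc2cc(CO)c1CCCl
F10 | step 3 | 1,1,7,7-tetrabromo-4,4-dimethylhepta-1,6-diene | BrC(Br)=CCC(C)(C)CC=C(Br)Br
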